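The ring is numbered C1 (CH–O-angelate), C2=C3 (C3 bears CH2OH), C4 (C=O), C5 (CH–O-epoxy ester), C6 (CH–iPr). It is assembled from two three-carbon pieces: the enol silane of an α-acyloxy ketone (C3–C4–C5, already carrying the epoxy ester and the protected hydroxymethyl arm) and 4-methylpent-2-enal (C2–C1–C6). One amine-catalysed pot performs Mukaiyama–Michael addition (C5–C6), enamine α-angeloyloxylation with diangeloyl peroxide (C1–O) and aldol condensation (C2=C3). It exploits the 1,5-relationship of the C4 ketone and C2 in the cyclohexenone and the enolisable C5–H: one prolinol catalyst sets C6 and C1, and C5 equilibrates to the trans ester.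

Key step: step 9

Assumption: in the fallback to step 2 the 1-phenylethylamine enantiomer is taken to be the one whose salt with the (2R,3R)-acid is the less soluble diastereomer.

Step 1
Reactants: 1 angelic acid, (2Z)-2-methylbut-2-enoic acid
Product: 2 (2Z)-2-methylbut-2-en-1-ol
Conditions: LiAlH4, Et2O, 0 °C to rt
Reagents that add atoms: none
Why: Hydride reduction of the carboxylic acid proceeds by 1,2-attack at the carbonyl group, so the trisubstituted Z-alkene should be carried over unchanged.

Step 2
Reactants: 2 (2Z)-2-methylbut-2-en-1-ol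
Product: 3 [(2S,3R)-2,3-dimethyloxiran-2-yl]methanol
Conditions: Ti(OiPr)4 (10 mol%), L-(+)-diethyl tartrate (12 mol%), t-BuOOH, 4 Å MS, CH2Cl2, −20 °C
Reagents that add atoms: tert-butyl hydroperoxide, CC(C)(C)OO
Why: Sharpless asymmetric epoxidation: in the titanium–tartrate–allyl alkoxide complex L-(+)-tartrate directs oxygen to the face that gives the (2S,3R)-epoxide of a Z-allylic alcohol, and the syn oxygen transfer keeps the two methyl groups trans as in the alkene.

Step 3
Reactants: 3 [(2S,3R)-2,3-dimethyloxiran-2-yl]methanol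
Product: 4 (2R,3R)-2,3-dimethyloxirane-2-carboxylic acid
Conditions: RuCl3·xH2O (2 mol%), NaIO4, CCl4/MeCN/H2O, rt
Reagents that add atoms: sodium periodate, [Na+].[O-]I(=O)(=O)=O
Why: Catalytic RuO4 oxidation takes the primary alcohol to the acid without opening the epoxide; no stereocentre is touched, and the C2 descriptor changes from S to R only through the CIP priority of the new carboxyl group.

Step 4
Reactants: 5 4-hydroxybutan-2-one
Product: 6 4-[(tert-butyldimethylsilyl)oxy]butan-2-one
Conditions: TBSCl, imidazole, DMF, rt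
Reagents that add atoms: tert-butyldimethylsilyl chloride, CC(C)(C)[Si](C)(C)Cl
Why: Silyl ether formation at the primary alcohol masks the oxygen of the future hydroxymethyl group.

Step 5
Reactants: 6 4-[(tert-butyldimethylsilyl)oxy]butan-2-one
Product: 8 1-bromo-4-[(tert-butyldimethylsilyl)oxy]butan-2-one, via kinetic trimethylsilyl enol ether 7 (not isolated)
Conditions: LDA, THF, −78 °C; TMSCl; then NBS, THF, −78 to 0 °C
Reagents that add atoms: N-bromosuccinimide, O=C1CCC(=O)N1Br
Why: Kinetic deprotonation occurs at the methyl group, which also avoids the enolate that could expel the β-silyloxy group, and the terminal enol silane is brominated regiospecifically (α-bromination of a ketone through its silyl enol ether).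

Step 6
Reactants: 4 (2R,3R)-2,3-dimethyloxirane-2-carboxylic acid; 8 1-bromo-4-[(tert-butyldimethylsilyl)oxy]butan-2-one
Product: 9 4-[(tert-butyldimethylsilyl)oxy]-2-oxobutyl (2R,3R)-2,3-dimethyloxirane-2-carboxylate
Conditions: Cs2CO3 (0.55 equiv), DMF, 0 °C to rt
Reagents that add atoms: none
Why: The caesium carboxylate displaces bromide from the activated α-bromo ketone (SN2 O-alkylation of a carboxylate), a mild esterification that does not involve the epoxide stereocentres.

Step 7
Reactants: 9 4-[(tert-butyldimethylsilyl)oxy]-2-oxobutyl (2R,3R)-2,3-dimethyloxirane-2-carboxylate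
Product: 10 (1Z)-4-[(tert-butyldimethylsilyl)oxy]-2-[(trimethylsilyl)oxy]but-1-en-1-yl (2R,3R)-2,3-dimethyloxirane-2-carboxylate
Conditions: LiHMDS, TMSCl (in situ quench), THF, −78 °C
Reagents that add atoms: chlorotrimethylsilane, C[Si](C)(C)Cl
Why: The methylene between the ketone and the acyloxy group is the most acidic site and the ester has no α-hydrogen, so kinetic enolisation with internal silyl quench should give the chelated Z-enol silane (silyl enol ether formation); its geometry is of no consequence later.

Step 8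
Reactants: 1 angelic acid, (2Z)-2-methylbut-2-enoic acid (2 equiv)
Product: 11 bis[(2Z)-2-methylbut-2-enoyl] peroxide (diangeloyl peroxide)
Conditions: DCC, urea–H2O2, CH2Cl2, 0 °C, dark
Reagents that add atoms: hydrogen peroxide, OO
Why: Carbodiimide activation of the acid and acylation of hydrogen peroxide on both oxygens give the diacyl peroxide (the angelic analogue of dibenzoyl peroxide) under neutral conditions at 0 °C, which should preserve the Z-alkenes.

Step 9
Reactants: 10 (1Z)-4-[(tert-butyldimethylsilyl)oxy]-2-[(trimethylsilyl)oxy]but-1-en-1-yl (2R,3R)-2,3-dimethyloxirane-2-carboxylate (1.3 equiv); 12 (2E)-4-methylpent-2-enal (limiting); 11 diangeloyl peroxide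
Product: 15 (1R,5S,6R)-3-{[(tert-butyldimethylsilyl)oxy]methyl}-5-{[(2R,3R)-2,3-dimethyloxirane-2-carbonyl]oxy}-4-oxo-6-(propan-2-yl)cyclohex-2-en-1-yl (2Z)-2-methylbut-2-enoate, via Michael aldehyde 13 (not isolated), via α-angeloyloxy aldehyde 14 (not isolated)
Conditions: (S)-α,α-diphenylprolinol TMS ether (20 mol%), 4-nitrobenzoic acid (20 mol%), H2O (2 equiv), CH2Cl2, −20 °C; then 11, hydroquinone (10 mol%), THF, 0 °C; then CSA (0.3 equiv), 4 Å MS, 35 °C (one pot)
Reagents that add atoms: none
Why: The (S)-prolinol ether converts 12 into an E-iminium ion whose CPh2OTMS group shields one face, so that enol silane 10 adds to C6 from the open face in a Mukaiyama–Michael reaction (C5–C6, 6R), and the same amine then turns aldehyde 13 into its E-enamine, which attacks the O–O bond of 11 again from the open face and places the angelate on C1 syn to the new C–C bond (1R, the cis-OAng/iPr relationship of the ring). Acid finally enolises the C4 ketone towards C3 and the enol adds to the aldehyde C2 in a 6-(enolendo)-exo-trig aldol closure, and loss of water gives the C2=C3 enone. The closest known reaction types are the amine-catalysed conjugate addition/α-functionalisation cascade of enals, the enamine α-acyloxylation of aldehydes with diacyl peroxides and the Michael/aldol-condensation [3+3] annulation of enals with ketones. C5 is formed as a mixture, but as the α-carbon of the C4 ketone it should equilibrate under the acid to the epimer with the ester trans to the isopropyl group, the only one that avoids both a syn-axial clash with the C1 angelate and an extra gauche contact. The step needs 1,4- instead of 1,2-addition of 10 (secured by the iminium ion), oxygenation of C1 before ring closure (secured by making 12 the limiting reagent and withholding the acid until 11 is consumed) and closure through C3 only (enolisation towards C5 or of the aldehyde could only give four-membered rings).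

Step 10
Reactants: 15 (1R,5S,6R)-3-{[(tert-butyldimethylsilyl)oxy]methyl}-5-{[(2R,3R)-2,3-dimethyloxirane-2-carbonyl]oxy}-4-oxo-6-(propan-2-yl)cyclohex-2-en-1-yl (2Z)-2-methylbut-2-enoate
Product: 16 (1R,5S,6R)-5-{[(2R,3R)-2,3-dimethyloxirane-2-carbonyl]oxy}-3-(hydroxymethyl)-4-oxo-6-(propan-2-yl)cyclohex-2-en-1-yl (2Z)-2-methylbut-2-enoate
Conditions: HF·pyridine, pyridine, THF, 0 °C
Reagents that add atoms: none
Why: Fluoride cleaves the primary silyl ether (desilylation) in a buffered, weakly acidic medium that should leave the glycidic ester, the allylic angelate and the enone untouched and avoids base-induced acyl migration or epimerisation.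

Compound list
1 | angelic acid, (2Z)-2-methylbut-2-enoic acid | C/C=C(/C)C(=O)O | starting material
2 | (2Z)-2-methylbut-2-en-1-ol | C/C=C(/C)CO | intermediate
3 | [(2S,3R)-2,3-dimethyloxiran-2-yl]methanol | OC[C@]1(C)O[C@@H]1C | intermediate
4 | (2R,3R)-2,3-dimethyloxirane-2-carboxylic acid | OC(=O)[C@]1(C)O[C@@H]1C | intermediate
5 | 4-hydroxybutan-2-one | CC(=O)CCO | starting material
6 | 4-[(tert-butyldimethylsilyl)oxy]butan-2-one | CC(=O)CCO[Si](C)(C)C(C)(C)C | intermediate
7 | tert-butyldimethyl{[3-(trimethylsilyloxy)but-3-en-1-yl]oxy}silane | C=C(O[Si](C)(C)C)CCO[Si](C)(C)C(C)(C)C | intermediate (not isolated)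
8 | 1-bromo-4-[(tert-butyldimethylsilyl)oxy]butan-2-one | BrCC(=O)CCO[Si](C)(C)C(C)(C)C | intermediate
9 | 4-[(tert-butyldimethylsilyl)oxy]-2-oxobutyl (2R,3R)-2,3-dimethyloxirane-2-carboxylate | CC(C)(C)[Si](C)(C)OCCC(=O)COC(=O)[C@]1(C)O[C@@H]1C | intermediate
10 | (1Z)-4-[(tert-butyldimethylsilyl)oxy]-2-[(trimethylsilyl)oxy]but-1-en-1-yl (2R,3R)-2,3-dimethyloxirane-2-carboxylate | CC(C)(C)[Si](C)(C)OCC/C(O[Si](C)(C)C)=C/OC(=O)[C@]1(C)O[C@@H]1C | intermediate
11 | bis[(2Z)-2-methylbut-2-enoyl] peroxide (diangeloyl peroxide) | C/C=C(/C)C(=O)OOC(=O)/C(C)=C\C | intermediate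
12 | (2E)-4-methylpent-2-enal | CC(C)/C=C/C=O | starting material
13 | (3S)-7-[(tert-butyldimethylsilyl)oxy]-4-{[(2R,3R)-2,3-dimethyloxirane-2-carbonyl]oxy}-5-oxo-3-(propan-2-yl)heptanal (C4 epimers) | O=CC[C@@H](C(C)C)C(OC(=O)[C@]1(C)O[C@@H]1C)C(=O)CCO[Si](C)(C)C(C)(C)C | intermediate (not isolated)
14 | (2S,3R)-7-[(tert-butyldimethylsilyl)oxy]-4-{[(2R,3R)-2,3-dimethyloxirane-2-carbonyl]oxy}-2-{[(2Z)-2-methylbut-2-enoyl]oxy}-5-oxo-3-(propan-2-yl)heptanal (C4 epimers) | O=C[C@@H](OC(=O)/C(C)=C\C)[C@@H](C(C)C)C(OC(=O)[C@]1(C)O[C@@H]1C)C(=O)CCO[Si](C)(C)C(C)(C)C | intermediate (not isolated)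
15 | (1R,5S,6R)-3-{[(tert-butyldimethylsilyl)oxy]methyl}-5-{[(2R,3R)-2,3-dimethyloxirane-2-carbonyl]oxy}-4-oxo-6-(propan-2-yl)cyclohex-2-en-1-yl (2Z)-2-methylbut-2-enoate | C/C=C(/C)C(=O)O[C@@H]1C=C(CO[Si](C)(C)C(C)(C)C)C(=O)[C@@H](OC(=O)[C@]2(C)O[C@@H]2C)[C@@H]1C(C)C | intermediate
16 | (1R,5S,6R)-5-{[(2R,3R)-2,3-dimethyloxirane-2-carbonyl]oxy}-3-(hydroxymethyl)-4-oxo-6-(propan-2-yl)cyclohex-2-en-1-yl (2Z)-2-methylbut-2-enoate | C/C=C(/C)C(=O)O[C@@H]1C=C(CO)C(=O)[C@@H](OC(=O)[C@]2(C)O[C@@H]2C)[C@@H]1C(C)C | target

Total step count: 10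
Longest linear sequence: 7 steps (steps 1, 2, 3, 6, 7, 9, 10)

Steps most likely to fail

1. Step 9 (key step). What may go wrong:
- ring closure of 13 to the enone before the oxygen has been placed on C1;
- loss of the C1 configuration by enolisation of the α-acyloxy aldehyde during the acid stage, after which the epimer would close more easily through an all-equatorial transition state;
- radical decomposition of the peroxide or oxidation of the amine catalyst;
- hydrolysis of the enol silane before the conjugate addition.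

Fallback (sets out from 9, comes back at 15): the C1 oxygen is carried in by the enal and its configuration is corrected afterwards, so no peroxide and no oxygenation stage are needed. [(4-Methoxybenzyl)oxy]acetaldehyde and isobutyraldehyde are condensed (pyrrolidine, propionic acid) to (2Z)-2-[(4-methoxybenzyl)oxy]-4-methylpent-2-enal F1. Ketone 9 and F1 are joined in a two-component Michael/aldol-condensation domino under a cinchona-derived primary amine salt (9-amino-9-deoxy-epi-quinine or its quinidine-derived pseudoenantiomer, whichever delivers 6R, with TFA). This still forms C5–C6 and C2=C3 in one operation and passes through the keto aldehyde F2, whose α-alkoxy aldehyde centre epimerises through the enamine and should close through the all-equatorial transition state to the 1-epi PMB ether F3. DDQ frees the 1-epi alcohol F4. Mitsunobu esterification with angelic acid 1 (PPh3, DIAD) then inverts C1, as in the conversion of equatorial 2-alkylcyclohexanols into their axial esters, and gives 15.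

2. Step 7. What may go wrong:
- deprotonation on the C3 side followed by loss of silanolate;
- O-to-O acyl shift within the enolate;
- hydrolysis of the labile enol silane on isolation.

Fallback (sets out from 8, comes back at 15): the epoxy ester is attached after the ring has been built, which removes the acyloxy ketone from the enolisation. Sodium formate in aqueous ethanol converts 8 into 4-[(tert-butyldimethylsilyl)oxy]-1-hydroxybutan-2-one F5. TMSCl/Et3N gives the ene-1,2-diol bis(trimethylsilyl) ether F6, an acyloin-type enol silane that cannot undergo acyl shift. F6 takes the place of 10 in step 9: the Mukaiyama–Michael addition should give the silyloxy aldehyde F7, the oxygenation the α-angeloyloxy aldehyde F8, and the acid stage closes the ring and removes the C5 silyl ether to give the C5-hydroxy enone F9. Yamaguchi esterification of F9 with acid 4 (2,4,6-trichlorobenzoyl chloride, Et3N, DMAP) gives 15.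

3. Step 2. What may go wrong:
- slow and incompletely face-selective oxygen transfer to a Z-trisubstituted allylic alcohol;
- loss of the small, water-soluble epoxy alcohol during isolation.

Fallback (sets out from 1, comes back at 4): resolution instead of asymmetric catalysis. Tungstate-catalysed epoxidation of angelic acid 1 with hydrogen peroxide (Na2WO4, pH 5–6), a stereospecific syn oxygen transfer, gives racemic (2R*,3R*)-2,3-dimethyloxirane-2-carboxylic acid F10. Crystallisation with 1-phenylethylamine (enantiomer chosen to precipitate the required acid) gives the 1-phenylethylammonium (2R,3R)-carboxylate F11, from which 4 is released with dilute acid. Steps 1 to 3 then fall away.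

Further compounds
F1 | step 9 | (2Z)-2-[(4-methoxybenzyl)oxy]-4-methylpent-2-enal | COc1ccc(CO/C(C=O)=C\C(C)C)cc1
F2 | step 9 | (3R)-7-[(tert-butyldimethylsilyl)oxy]-4-{[(2R,3R)-2,3-dimethyloxirane-2-carbonyl]oxy}-2-[(4-methoxybenzyl)oxy]-5-oxo-3-(propan-2-yl)heptanal (C2 and C4 epimers, not isolated) | COc1ccc(COC(C=O)[C@@H](C(C)C)C(OC(=O)[C@]2(C)O[C@@H]2C)C(=O)CCO[Si](C)(C)C(C)(C)C)cc1
F3 | step 9 | (1S,5S,6R)-3-{[(tert-butyldimethylsilyl)oxy]methyl}-5-[(4-methoxybenzyl)oxy]-2-oxo-6-(propan-2-yl)cyclohex-3-en-1-yl (2R,3R)-2,3-dimethyloxirane-2-carboxylate | COc1ccc(CO[C@H]2C=C(CO[Si](C)(C)C(C)(C)C)C(=O)[C@@H](OC(=O)[C@]3(C)O[C@@H]3C)[C@@H]2C(C)C)cc1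
F4 | step 9 | (1S,5S,6R)-3-{[(tert-butyldimethylsilyl)oxy]methyl}-5-hydroxy-2-oxo-6-(propan-2-yl)cyclohex-3-en-1-yl (2R,3R)-2,3-dimethyloxirane-2-carboxylate | O[C@H]1C=C(CO[Si](C)(C)C(C)(C)C)C(=O)[C@@H](OC(=O)[C@]2(C)O[C@@H]2C)[C@@H]1C(C)C
F5 | step 7 | 4-[(tert-butyldimethylsilyl)oxy]-1-hydroxybutan-2-one | OCC(=O)CCO[Si](C)(C)C(C)(C)C
F6 | step 7 | (1Z)-4-[(tert-butyldimethylsilyl)oxy]-1,2-bis[(trimethylsilyl)oxy]but-1-ene | C[Si](C)(C)O/C=C(\O[Si](C)(C)C)CCO[Si](C)(C)C(C)(C)C
F7 | step 7 | (3S)-7-[(tert-butyldimethylsilyl)oxy]-5-oxo-3-(propan-2-yl)-4-[(trimethylsilyl)oxy]heptanal (C4 epimers, not isolated) | O=CC[C@@H](C(C)C)C(O[Si](C)(C)C)C(=O)CCO[Si](C)(C)C(C)(C)C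
F8 | step 7 | (2S,3R)-7-[(tert-butyldimethylsilyl)oxy]-2-{[(2Z)-2-methylbut-2-enoyl]oxy}-5-oxo-3-(propan-2-yl)-4-[(trimethylsilyl)oxy]heptanal (C4 epimers, not isolated) | O=C[C@@H](OC(=O)/C(C)=C\C)[C@@H](C(C)C)C(O[Si](C)(C)C)C(=O)CCO[Si](C)(C)C(C)(C)C
F9 | step 7 | (1R,5S,6S)-3-{[(tert-butyldimethylsilyl)oxy]methyl}-5-hydroxy-4-oxo-6-(propan-2-yl)cyclohex-2-en-1-yl (2Z)-2-methylbut-2-enoate | C/C=C(/C)C(=O)O[C@@H]1C=C(CO[Si](C)(C)C(C)(C)C)C(=O)[C@@H](O)[C@@H]1C(C)C
F10 | step 2 | rac-(2R,3R)-2,3-dimethyloxirane-2-carboxylic acid | OC(=O)[C@]1(C)O[C@@H]1C.OC(=O)[C@@]1(C)O[C@H]1C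
F11 | step 2 | 1-phenylethan-1-aminium (2R,3R)-2,3-dimethyloxirane-2-carboxylate (one diastereomer; the SMILES omits the configuration of the amine) | CC([NH3+])c1ccccc1.[O-]C(=O)[C@]1(C)O[C@@H]1C
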